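**Strategy**

The route rests on cutting the C9–C10 bond next to the bridging ether oxygen. C10 is a ketal-level carbon (O–C10) and C8 can carry a masked oxygen, so C8–C9 maps onto a 2-(silylmethyl)allyl nucleophile and C10 onto a cyclic oxocarbenium ion. In one operation an intramolecular Sakurai cyclisation closes the oxepane ring O–C5–C6–C7–C8–C9–C10 and with it the ten-membered carbocycle, giving the 11-oxabicyclo[4.4.1]undecene. Both C10 epimers of the ketal converge on one quaternary bridgehead because the C5–O tether reaches only one face. The precursor is a 2-methoxy-2-methyl-tetrahydrooxepine (made by ketal-tethered RCM) attached to a trans α-methylene butyrolactone bearing the allylsilane.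

Key step: step 10

Remark: atom numbers follow the germacrane numbering of the target (C1–C10 ring carbons, C11/C12/C13 lactone α-carbon, carbonyl and methylene, C14 the C10 methyl, C15 the ester carbon). Compounds 1, 3, 11, 14 and 21 are taken as commercial.

**Route**

Step 1
Reactants: 1 (S)-5-(hydroxymethyl)furan-2(5H)-one
Product: 2 (S)-5-[(triethylsilyloxy)methyl]furan-2(5H)-one
Conditions: TESCl, imidazole, CH2Cl2, 0 °C
Reagents that add atoms: chlorotriethylsilane, CC[Si](CC)(CC)Cl
Why: Imidazole-promoted silylation masks the primary alcohol for the organometallic steps; the C6 stereocentre comes from the chiral pool and is untouched.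

Step 2
Reactants: 2 (S)-5-[(triethylsilyloxy)methyl]furan-2(5H)-one; 3 (2-bromoallyl)trimethylsilane
Product: 5 (4R,5S)-5-[(triethylsilyloxy)methyl]-4-[3-(trimethylsilyl)prop-1-en-2-yl]oxolan-2-one, via Grignard reagent 4 (not isolated)
Conditions: Mg, THF, rt (3 to 4); CuBr·SMe2 (10 mol%), THF, −78 °C, then 2; aq. NH4Cl
Reagents that add atoms: magnesium, [Mg] (kept only in intermediate 4)
Why: Copper-catalysed 1,4-addition of the alkenyl Grignard reagent to the butenolide should occur anti to the C6 CH2OTES group, setting C7 trans to C6 and installing the C8/C9 allylsilane.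

Step 3
Reactants: 5 (4R,5S)-5-[(triethylsilyloxy)methyl]-4-[3-(trimethylsilyl)prop-1-en-2-yl]oxolan-2-one
Product: 8 (4R,5S)-3-methylidene-5-[(triethylsilyloxy)methyl]-4-[3-(trimethylsilyl)prop-1-en-2-yl]oxolan-2-one, via Mannich base 6 (not isolated), via methiodide 7 (not isolated)
Conditions: LDA, THF, −78 °C; Eschenmoser's salt, −78 °C to rt; MeI, CH2Cl2, rt; aq. NaHCO3, rt
Reagents that add atoms: Eschenmoser's salt, C=[N+](C)C.[I-]; iodomethane, CI (methyl kept only in intermediate 7)
Why: Lactone-enolate Mannich reaction followed by N-methylation and Hofmann-type elimination is the classical α-methylenation of γ-butyrolactones, and the weak bicarbonate base should not isomerise the doubly allylic C7–H.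

Step 4
Reactants: 8 (4R,5S)-3-methylidene-5-[(triethylsilyloxy)methyl]-4-[3-(trimethylsilyl)prop-1-en-2-yl]oxolan-2-one
Product: 9 (4R,5S)-5-(hydroxymethyl)-3-methylidene-4-[3-(trimethylsilyl)prop-1-en-2-yl]oxolan-2-one
Conditions: PPTS (10 mol%), MeOH, 0 °C to rt
Reagents that add atoms: none
Why: Acid-catalysed methanolysis removes a primary TES ether under conditions too mild to protodesilylate the allylsilane.

Step 5
Reactants: 9 (4R,5S)-5-(hydroxymethyl)-3-methylidene-4-[3-(trimethylsilyl)prop-1-en-2-yl]oxolan-2-one
Product: 10 (2S,3R)-4-methylidene-5-oxo-3-[3-(trimethylsilyl)prop-1-en-2-yl]oxolane-2-carbaldehyde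
Conditions: Dess–Martin periodinane, CH2Cl2, 0 °C to rt; used crude
Reagents that add atoms: none
Why: Dess–Martin oxidation gives the α-acyloxy aldehyde without base, so C6 should not epimerise.

Step 6
Reactants: 10 (2S,3R)-4-methylidene-5-oxo-3-[3-(trimethylsilyl)prop-1-en-2-yl]oxolane-2-carbaldehyde; 11 methyl propiolate
Product: 13 methyl 2-[(R)-hydroxy[(2S,3R)-4-methylidene-5-oxo-3-[3-(trimethylsilyl)prop-1-en-2-yl]oxolan-2-yl]methyl]prop-2-enoate, via vinylalane 12 (not isolated)
Conditions: DIBAL-H, NMO, THF, 0 °C, then 11 (gives 12); then 10, 0 °C to rt; aq. Rochelle salt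
Reagents that add atoms: diisobutylaluminium hydride, CC(C)C[AlH]CC(C)C (Al and isobutyl kept only in intermediate 12)
Why: Vinylalumination (hydroalumination of the propiolate, then aldehyde addition) gives the Morita–Baylis–Hillman-type adduct without an amine nucleophile that would attack the α-methylene lactone, and polar Felkin–Anh attack anti to the C6–O bond should set C5 (R) with C5–O/C6–O anti, the minor epimer being removed by chromatography.

Step 7
Reactants: 14 methyl pent-4-enoate
Product: 15 2-methoxyhexa-1,5-diene
Conditions: Cp2TiMe2, THF, 65 °C, dark; distillation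
Reagents that add atoms: dimethyltitanocene, C[Ti](C)(C1C=CC=C1)C1C=CC=C1
Why: Petasis methylenation converts the ester carbonyl into the methyl enol ether and leaves the isolated terminal alkene alone.

Step 8
Reactants: 13 methyl 2-[(R)-hydroxy[(2S,3R)-4-methylidene-5-oxo-3-[3-(trimethylsilyl)prop-1-en-2-yl]oxolan-2-yl]methyl]prop-2-enoate; 15 2-methoxyhexa-1,5-diene
Product: 16 methyl 2-[(R)-[(2-methoxyhex-5-en-2-yl)oxy][(2S,3R)-4-methylidene-5-oxo-3-[3-(trimethylsilyl)prop-1-en-2-yl]oxolan-2-yl]methyl]prop-2-enoate (both ketal epimers)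
Conditions: 15 (3 equiv), PPTS (2 mol%), CH2Cl2, 0 °C; Et3N quench; Et3N-deactivated silica
Reagents that add atoms: none
Why: Markovnikov acid-catalysed addition of the secondary alcohol to the enol ether (as in MOP-ether formation) gives the mixed methyl ketal that already holds the C5–O–C10 link, and the C10 epimer mixture is of no consequence.

Step 9
Reactants: 16 mixed ketal (both ketal epimers)
Product: 17 methyl (7R)-2-methoxy-2-methyl-7-[(2S,3R)-4-methylidene-5-oxo-3-[3-(trimethylsilyl)prop-1-en-2-yl]oxolan-2-yl]-2,3,4,7-tetrahydrooxepine-6-carboxylate (both C2 epimers)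
Conditions: Grubbs II (5 mol%), CH2Cl2 (2 mM), 40 °C
Reagents that add atoms: none
Why: Ring-closing metathesis between the terminal alkene and the 2-substituted acrylate should close the oxepene with the ring-enforced cis C3=C4 geometry, since the 1,1-disubstituted allylsilane and the α-methylene lactone are too hindered or electron-poor to compete.

Step 10
Reactants: 17 cyclic mixed ketal (both C2 epimers)
Product: 18 11-oxabicyclo[4.4.1]undecene-fused α-methylene lactone with exocyclic methylene at C8 (target skeleton with C8=CH2; C5, C6, C7 and C10 as in the target)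
Conditions: TMSOTf (0.2 equiv), 2,6-di-tert-butyl-4-methylpyridine (0.3 equiv), CH2Cl2, −78 to −40 °C; Et3N quench
Reagents that add atoms: none
Why: TMSOTf ionises the C10–OMe bond of either ketal epimer to the same seven-membered cyclic oxocarbenium ion (C10=O+–C5); the terminal CH2 of the 2-substituted allylsilane (the future C9) attacks C10 in an SE2′ sense and the β-silyl cation collapses to the exocyclic C8 methylene, the silyl group leaving as MeOSiMe3. The closest known reaction type is the intramolecular Hosomi–Sakurai (allylsilane–oxocarbenium) cyclisation used for oxepanes and other 4-methylene cyclic ethers. One bond closes two rings: the oxepane O–C5–C6–C7–C8–C9–C10 in a 7-endo mode with respect to both the C=O+ and the C8=C9 π-bonds, and thereby the ten-membered carbocycle C1–C10 as a bridging closure. The only new stereocentre, C10, is controlled by C5, because the four-carbon tether on C5 can reach only the oxocarbenium face syn to the C5–C6 bond (an in,out bicyclo[4.4.1] isomer is not accessible), so both ketal epimers should converge on (10S). The step needs C-attack at C10 to outrun protodesilylation and ring-opening or elimination of the cation: the β-silicon effect and the hindered pyridine base should secure the first, elimination to the enol ether is reversible, and the enoate and α-methylene lactone are not activated by TMSOTf at −78 °C.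

Step 11
Reactants: 18 bicyclic C8-methylene compound
Product: 20 (5R,6S,7R,8R,10S)-8-hydroxy compound (the target lacking its C8 acyl group), via C8 ketone 19 (not isolated)
Conditions: O3, CH2Cl2/MeOH 4:1, Sudan Red 7B, −78 °C; Me2S, −78 to 0 °C; CeCl3·7H2O, NaBH4, −78 °C
Reagents that add atoms: ozone, [O-][O+]=O
Why: Ozonolysis should cleave the only electron-rich alkene (exocyclic C8=CH2) before the two acceptor-substituted alkenes, and Luche reduction of the crude ketone should deliver hydride from the exo face (the side of the one-atom oxygen bridge, anti to C11), setting C8 (R) with the hydroxyl cis to C11.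

Step 12
Reactants: 21 (E)-2-methylbut-2-en-1-ol
Product: 22 [(2R,3R)-2,3-dimethyloxiran-2-yl]methanol
Conditions: Ti(OiPr)4 (10 mol%), D-(−)-diethyl tartrate (12 mol%), t-BuOOH, 4 Å MS, CH2Cl2, −20 °C
Reagents that add atoms: tert-butyl hydroperoxide, CC(C)(C)OO
Why: Sharpless asymmetric epoxidation with D-(−)-diethyl tartrate should give the (2R,3R)-epoxy alcohol by reagent control, fixing both epoxide centres (methyl groups cis, as in the alkene).

Step 13
Reactants: 22 [(2R,3R)-2,3-dimethyloxiran-2-yl]methanol
Product: 23 (2S,3R)-2,3-dimethyloxirane-2-carboxylic acid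
Conditions: RuCl3·xH2O (2 mol%), NaIO4, MeCN/EtOAc/H2O, 0 °C to rt
Reagents that add atoms: sodium periodate, [Na+].[O-]I(=O)(=O)=O
Why: Ruthenium tetroxide generated in situ oxidises primary 2,3-epoxy alcohols to glycidic acids without opening the epoxide; the C2 descriptor changes to S only through CIP priorities.

Step 14
Reactants: 20 (5R,6S,7R,8R,10S)-8-hydroxy compound; 23 (2S,3R)-2,3-dimethyloxirane-2-carboxylic acid
Product: 25 CNP0240298.1, via mixed anhydride 24 (not isolated)
Conditions: 2,4,6-trichlorobenzoyl chloride, Et3N, THF, 0 °C to rt (23 to 24); then 20, DMAP, toluene, rt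
Reagents that add atoms: 2,4,6-trichlorobenzoyl chloride, O=C(Cl)c1c(Cl)cc(Cl)cc1Cl (kept only in intermediate 24)
Why: Yamaguchi esterification acylates the hindered secondary C8 alcohol with retention at C8 and at both epoxide centres, and the mild base at room temperature should limit translactonisation to the 8,12-olide.

**Compound list**

1 | (S)-5-(hydroxymethyl)furan-2(5H)-one | O=C1O[C@H](CO)C=C1 | starting material
2 | (S)-5-[(triethylsilyloxy)methyl]furan-2(5H)-one | O=C1O[C@H](CO[Si](CC)(CC)CC)C=C1 | intermediate
3 | (2-bromoallyl)trimethylsilane | C=C(Br)C[Si](C)(C)C | starting material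
4 | [3-(trimethylsilyl)prop-1-en-2-yl]magnesium bromide | C=C(C[Si](C)(C)C)[Mg]Br | intermediate
5 | (4R,5S)-5-[(triethylsilyloxy)methyl]-4-[3-(trimethylsilyl)prop-1-en-2-yl]oxolan-2-one | O=C1O[C@H](CO[Si](CC)(CC)CC)[C@@H](C(=C)C[Si](C)(C)C)C1 | intermediate
6 | (4R,5S)-3-[(dimethylamino)methyl]-5-[(triethylsilyloxy)methyl]-4-[3-(trimethylsilyl)prop-1-en-2-yl]oxolan-2-one (C3 epimers) | O=C1O[C@H](CO[Si](CC)(CC)CC)[C@@H](C(=C)C[Si](C)(C)C)C1CN(C)C | intermediate
7 | N-methyl quaternary ammonium iodide of 6 | O=C1O[C@H](CO[Si](CC)(CC)CC)[C@@H](C(=C)C[Si](C)(C)C)C1C[N+](C)(C)C.[I-] | intermediate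
8 | (4R,5S)-3-methylidene-5-[(triethylsilyloxy)methyl]-4-[3-(trimethylsilyl)prop-1-en-2-yl]oxolan-2-one | C=C1C(=O)O[C@H](CO[Si](CC)(CC)CC)[C@H]1C(=C)C[Si](C)(C)C | intermediate
9 | (4R,5S)-5-(hydroxymethyl)-3-methylidene-4-[3-(trimethylsilyl)prop-1-en-2-yl]oxolan-2-one | C=C1C(=O)O[C@H](CO)[C@H]1C(=C)C[Si](C)(C)C | intermediate
10 | (2S,3R)-4-methylidene-5-oxo-3-[3-(trimethylsilyl)prop-1-en-2-yl]oxolane-2-carbaldehyde | C=C1C(=O)O[C@H](C=O)[C@H]1C(=C)C[Si](C)(C)C | intermediate
11 | methyl propiolate | C#CC(=O)OC | starting material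
12 | methyl 2-(diisobutylalumanyl)prop-2-enoate | C=C(C(=O)OC)[Al](CC(C)C)CC(C)C | intermediate
13 | methyl 2-[(R)-hydroxy[(2S,3R)-4-methylidene-5-oxo-3-[3-(trimethylsilyl)prop-1-en-2-yl]oxolan-2-yl]methyl]prop-2-enoate | C=C1C(=O)O[C@H]([C@H](O)C(=C)C(=O)OC)[C@H]1C(=C)C[Si](C)(C)C | intermediate
14 | methyl pent-4-enoate | C=CCCC(=O)OC | starting material
15 | 2-methoxyhexa-1,5-diene | C=CCCC(=C)OC | intermediate
16 | mixed methyl ketal of 13 at the C5 oxygen with the hex-5-en-2-one unit (both ketal epimers) | C=C1C(=O)O[C@H]([C@H](OC(C)(OC)CCC=C)C(=C)C(=O)OC)[C@H]1C(=C)C[Si](C)(C)C | intermediate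
17 | methyl (7R)-2-methoxy-2-methyl-7-[(2S,3R)-4-methylidene-5-oxo-3-[3-(trimethylsilyl)prop-1-en-2-yl]oxolan-2-yl]-2,3,4,7-tetrahydrooxepine-6-carboxylate (both C2 epimers) | C=C1C(=O)O[C@H]([C@@H]2OC(C)(OC)CCC=C2C(=O)OC)[C@H]1C(=C)C[Si](C)(C)C | intermediate
18 | target skeleton with exocyclic methylene at C8 (C5, C6, C7, C10 as in target) | C=C1C(=O)O[C@H]2[C@H]1C(=C)C[C@]1(C)CCC=C(C(=O)OC)[C@H]2O1 | intermediate
19 | C8 ketone of the target skeleton | C=C1C(=O)O[C@H]2[C@H]1C(=O)C[C@]1(C)CCC=C(C(=O)OC)[C@H]2O1 | intermediate
20 | (5R,6S,7R,8R,10S)-8-hydroxy compound (des-acyl target) | C=C1C(=O)O[C@H]2[C@H]1[C@H](O)C[C@]1(C)CCC=C(C(=O)OC)[C@H]2O1 | intermediate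
21 | (E)-2-methylbut-2-en-1-ol | C/C=C(\C)CO | starting material
22 | [(2R,3R)-2,3-dimethyloxiran-2-yl]methanol | OC[C@@]1(C)O[C@@H]1C | intermediate
23 | (2S,3R)-2,3-dimethyloxirane-2-carboxylic acid | OC(=O)[C@@]1(C)O[C@@H]1C | intermediate
24 | (2S,3R)-2,3-dimethyloxirane-2-carboxylic 2,4,6-trichlorobenzoic anhydride | O=C(OC(=O)[C@@]1(C)O[C@@H]1C)c1c(Cl)cc(Cl)cc1Cl | intermediate
25 | CNP0240298.1 | C=C1C(=O)O[C@H]2[C@H]1[C@H](OC(=O)[C@@]1(C)O[C@@H]1C)C[C@]1(C)CCC=C(C(=O)OC)[C@H]2O1 | target

**Step count and risks**

Total step count: 14. Longest linear sequence: 11 steps (steps 1–6, 8–11 and 14).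

Steps most likely to fail:

1. Step 10 (key step). The allylsilane may be protodesilylated, or the oxocarbenium ion may open or eliminate, before the strained bridging closure takes place. Fallback: reverse the order of the two ring closures. Setting out from the acyclic mixed ketal 16, TMSOTf and the hindered pyridine base at −78 °C would ionise the ketal and the allylsilane would close the oxepane through an unbridged oxocarbenium ion to give the monocyclic 4-methyleneoxepane carrying the acrylate at C5 and methyl plus but-3-enyl at C10 F1. Ring-closing metathesis (Grubbs II) of the C10 epimer with the butenyl chain cis to the acrylate would then form the oxepene and come back to the route at 18. The price is loss of the C10 control that the bridged closure gives.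

2. Step 6. Facial selectivity at C5 may be low, the α-acyloxy aldehyde may epimerise at C6, or the alane may attack the lactone. Fallback: aldol addition followed by selenoxide elimination in place of vinyl-metal addition. Setting out from aldehyde 10, the lithium enolate of methyl 2-(phenylselanyl)propanoate (LDA, THF, −78 °C; CC([Se]c1ccccc1)C(=O)OC) would add in a Felkin sense to give the β-hydroxy-α-selanyl ester F2. Oxidation (H2O2, pyridine, CH2Cl2, 0 °C) and selenoxide syn-elimination toward the methyl group would come back to the route at 13.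

3. Step 11. Ozone may over-oxidise the acceptor alkenes, the ketone 19 may lose the C6 or C10 oxygen by β-elimination, or hydride may be delivered from the endo face. Fallback: correct C8 by substitution instead of by facial selectivity. Setting out from ketone 19, if reduction gives the C8-epimeric alcohol F3, Mitsunobu esterification with acid 23 (PPh3, DIAD, toluene, 0 °C to rt) would invert C8 and come back to the route directly at target 25, making step 14 unnecessary. This displacement is at a hindered, neopentyl-like centre and may itself be sluggish.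

Further compounds
F1 | step 10 | monocyclic 4-methyleneoxepane fused to the α-methylene lactone, with 1-(methoxycarbonyl)vinyl at C5 and methyl plus but-3-enyl at C10 (butenyl cis to the acrylate) | C=C1C(=O)O[C@H]2[C@H]1C(=C)C[C@](C)(CCC=C)O[C@@H]2C(=C)C(=O)OC
F2 | step 6 | methyl 3-hydroxy-2-methyl-2-(phenylselanyl)-3-[(2S,3R)-4-methylidene-5-oxo-3-[3-(trimethylsilyl)prop-1-en-2-yl]oxolan-2-yl]propanoate (3S; C2 epimers) | C=C1C(=O)O[C@H]([C@H](O)C(C)([Se]c2ccccc2)C(=O)OC)[C@H]1C(=C)C[Si](C)(C)C
F3 | step 11 | C8 epimer of alcohol 20 | C=C1C(=O)O[C@H]2[C@H]1[C@@H](O)C[C@]1(C)CCC=C(C(=O)OC)[C@H]2O1
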